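**Plan**
1. Cuts: (i) the eight phenolic OH groups go back to benzyl ethers. (ii) The interflavan bond C4 (ring C, upper unit)–C8 (ring D, lower unit) is cut to a flavan-4-ol and (−)-epigallocatechin. (iii) C2–C1' of the upper unit is cut (aryl addition to a chromone). (iv) O1–C2 and C2–C3 of the chromone are cut (acetophenone plus a C1 unit).
2. Enabling feature: C4 of the upper unit is benzylic to ring A, para (through C4a) to O-7 and ortho (through C8a) to O1. A C4–OH therefore leaves as water and gives a cation that is an O-alkylated ring-A p-quinone methide. C8 of ring D lies between O1 and O-7 and para to O-5, and is the most nucleophilic carbon of epigallocatechin. This is the electrophile/nucleophile pair assumed in proanthocyanidin biosynthesis.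
3. Forward order: ring C is closed first (chromone), then ring B is added at C2. The C4 ketone that activated this addition is reduced to the leaving group, the two monomers are joined, and all benzyl groups fall in one operation.
4. Stereochemistry: upper C2 (S) comes from Rh/chiral-diene catalysis. Upper C4 (R) is relayed from C2 in the coupling (pseudo-axial attack trans to the equatorial 2-aryl group). Lower C2 and C3 (R,R) come from the chiral pool.
5. Because the lower unit is enantiopure, any upper unit of the wrong hand ends up in a diastereomer that chromatography removes.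

Key step: step 5

Assumption: with (S,S)-Ph-bod* the aryl group is taken to add to the chromone face that gives 2S, by analogy with the (S)-3-arylcyclohexanones this ligand gives from 2-cyclohexenone; if the sense proves opposite, the (R,R)-ligand is used and nothing else changes.

Step 1
Reactants: 1 1-[4-(benzyloxy)-2-hydroxyphenyl]ethanone (4'-benzyloxy-2'-hydroxyacetophenone)
Product: 3 7-(benzyloxy)-4H-chromen-4-one, via enaminone 2 (not isolated)
Conditions: Me2NCH(OMe)2 (1.5 equiv), toluene, 100 °C; evaporate; conc. HCl, CH2Cl2, 40 °C
Reagents that add atoms: N,N-dimethylformamide dimethyl acetal, COC(OC)N(C)C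
Why: The acetyl methyl group condenses with the amide acetal to the enaminone 2, and under acid the ortho phenol adds to its β-carbon (6-endo-trig oxa-Michael addition) with expulsion of dimethylamine, which is the standard enaminone synthesis of 2,3-unsubstituted chromones; the benzyl ether is inert and no stereocentre arises.

Step 2
Reactants: 3 7-(benzyloxy)-4H-chromen-4-one; 4 [3,4-bis(benzyloxy)phenyl]boronic acid
Product: 5 (2S)-7-(benzyloxy)-2-[3,4-bis(benzyloxy)phenyl]chroman-4-one (tri-O-benzyl-(S)-butin)
Conditions: 4 (2 equiv), [RhCl(C2H4)2]2 (2.5 mol %), (1S,4S)-2,5-diphenylbicyclo[2.2.2]octa-2,5-diene [(S,S)-Ph-bod*] (5.5 mol %), KOH (0.1 equiv), toluene/H2O 20:1, 40 °C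
Reagents that add atoms: none
Why: Rhodium-catalysed asymmetric 1,4-addition of an arylboronic acid (Hayashi–Miyaura reaction), a type known for chromones, in which the aryl–Rh species held by the C2-symmetric diene inserts the C2=C3 bond on one enantiotopic face and sets C2 as S, while the almost neutral and largely non-aqueous medium should hold back 1,2-addition and the retro-oxa-Michael ring opening that would racemise 5.

Step 3
Reactants: 5 (2S)-7-(benzyloxy)-2-[3,4-bis(benzyloxy)phenyl]chroman-4-one
Product: 6 (2S,4S)-7-(benzyloxy)-2-[3,4-bis(benzyloxy)phenyl]chroman-4-ol (2,4-cis-flavan-4-ol)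
Conditions: NaBH4, THF/MeOH, 0 °C
Reagents that add atoms: none
Why: Borohydride reduction of a flavanone, in which hydride attacks C4 pseudo-axially on the face of H-2 and gives the equatorial alcohol cis to the 2-aryl group (4S); reduction is much faster than base-induced ring opening so that C2 is kept, and the C4 configuration is of no consequence because step 5 erases it.

Step 4
Reactants: 7 (−)-epigallocatechin, (2R,3R)-2-(3,4,5-trihydroxyphenyl)chromane-3,5,7-triol
Product: 8 (2R,3R)-5,7-bis(benzyloxy)-2-[3,4,5-tris(benzyloxy)phenyl]chroman-3-ol (penta-O-benzyl-epigallocatechin)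
Conditions: BnBr (5.5 equiv), K2CO3 (6 equiv), degassed DMF, Ar, 0 °C → rt
Reagents that add atoms: benzyl bromide, BrCc1ccccc1
Why: Williamson etherification in which carbonate deprotonates only the five phenols and not the secondary 3-OH, so that benzylation stops at the pentaether, while low temperature and exclusion of oxygen hold back C2 epimerisation, C-benzylation and pyrogallol oxidation; both stereocentres come unchanged from 7.

Step 5
Reactants: 6 (2S,4S)-7-(benzyloxy)-2-[3,4-bis(benzyloxy)phenyl]chroman-4-ol; 8 (2R,3R)-5,7-bis(benzyloxy)-2-[3,4,5-tris(benzyloxy)phenyl]chroman-3-ol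
Product: 10 (2R,3R)-5,7-bis(benzyloxy)-8-{(2S,4R)-7-(benzyloxy)-2-[3,4-bis(benzyloxy)phenyl]chroman-4-yl}-2-[3,4,5-tris(benzyloxy)phenyl]chroman-3-ol (octa-O-benzyl ether of the target), via flavan-4-yl cation 9 (not isolated)
Conditions: 8 (2.5 equiv, excess recovered), BF3·OEt2 (0.3 equiv), CH2Cl2, −78 → −30 °C, slow addition of 6; Et3N quench
Reagents that add atoms: none
Why: The Lewis acid (and the BF3·H2O formed from it) ionises the C4–OH of 6 to the cation 9, whose charge is shared by O-7 (para to C4a, so that 9 is an O-benzylated ring-A p-quinone methide) and by O1 on C8a; C8 of 8 attacks C4 and loss of H-8 restores the aromatic ring, with water as the only by-product. The closest known reaction type is the Lewis-acid-mediated Friedel–Crafts union of C4-oxygenated benzylated flavans with benzylated flavan-3-ols, and of flavan-4-ols with phloroglucinol ethers, itself the laboratory copy of the presumed biosynthetic quinone methide/flavan-3-ol coupling; no ring is closed. The one new stereocentre, C4, is controlled by C2: in the half-chair of 9 the 2-aryl group is pseudo-equatorial, and the stereoelectronically favoured pseudo-axial attack that leads straight to a half-chair product takes place on the face of the axial H-2, that is trans to the 2-aryl group, which gives 4R (4β), whereas attack on the other face must pass a boat-like array and the pseudo-axial 4-aryl group also escapes the peri contact with H-5. Site selectivity on 8 (C8 over C6, ring E and the 3-OH) rests on the substrate: ring D alone carries three donor oxygens, C8 lies between one benzyloxy group and the tied-back ring oxygen whereas C6 is flanked by two freely rotating benzyloxy groups, and any 3-O-alkylation is reversible under the acid and drains to the C–C product. Cross-coupling should win over self-coupling because ring A of 6 is only a resorcinol diether while 8 is a phloroglucinol triether present in excess and 6 is added slowly, and the low temperature keeps the O1–C2 bonds of both units closed so that neither C2 is scrambled. Loss of H-3 from 9 to the flav-3-ene is reversible here, since protonation at C3 returns 9.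

Step 6
Reactants: 10 octa-O-benzyl ether of the target
Product: 11 (2R,3R)-8-[(2S,4R)-2-(3,4-dihydroxyphenyl)-7-hydroxychroman-4-yl]-2-(3,4,5-trihydroxyphenyl)chromane-3,5,7-triol (target, CNP0211965.1)
Conditions: H2 (1 atm), 20 % Pd(OH)2/C, THF/MeOH/H2O, rt; filtration, Sephadex LH-20, freeze-drying under N2
Reagents that add atoms: none
Why: Catalytic hydrogenolysis of aryl benzyl ethers under neutral conditions, the standard end game for benzylated proanthocyanidins, in which the eight exocyclic O–CH2Ph bonds are cleaved far faster than the endocyclic benzylic O1–C2 bonds and the C4–C8 bond is not touched, so that all four stereocentres persist.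

**Compound list**
1 | 1-[4-(benzyloxy)-2-hydroxyphenyl]ethanone | CC(=O)c1ccc(OCc2ccccc2)cc1O | starting material
2 | (E)-1-[4-(benzyloxy)-2-hydroxyphenyl]-3-(dimethylamino)prop-2-en-1-one | CN(C)/C=C/C(=O)c1ccc(OCc2ccccc2)cc1O | intermediate
3 | 7-(benzyloxy)-4H-chromen-4-one | O=c1ccoc2cc(OCc3ccccc3)ccc12 | intermediate
4 | [3,4-bis(benzyloxy)phenyl]boronic acid | OB(O)c1ccc(OCc2ccccc2)c(OCc2ccccc2)c1 | starting material
5 | (2S)-7-(benzyloxy)-2-[3,4-bis(benzyloxy)phenyl]chroman-4-one | c1ccccc1COc1ccc2c(c1)O[C@H](c1ccc(OCc3ccccc3)c(OCc3ccccc3)c1)CC2=O | intermediate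
6 | (2S,4S)-7-(benzyloxy)-2-[3,4-bis(benzyloxy)phenyl]chroman-4-ol | c1ccccc1COc1ccc2c(c1)O[C@H](c1ccc(OCc3ccccc3)c(OCc3ccccc3)c1)C[C@@H]2O | intermediate
7 | (−)-epigallocatechin, (2R,3R) | Oc1cc(O)c2c(c1)O[C@H](c1cc(O)c(O)c(O)c1)[C@H](O)C2 | starting material
8 | (2R,3R)-5,7-bis(benzyloxy)-2-[3,4,5-tris(benzyloxy)phenyl]chroman-3-ol | c1ccccc1COc1cc(OCc3ccccc3)c2c(c1)O[C@H](c1cc(OCc3ccccc3)c(OCc3ccccc3)c(OCc3ccccc3)c1)[C@H](O)C2 | intermediate
9 | (2S)-7-(benzyloxy)-2-[3,4-bis(benzyloxy)phenyl]chroman-4-ylium (O-benzylated ring-A p-quinone methide) | c1ccccc1COc1ccc2c(c1)O[C@H](c1ccc(OCc3ccccc3)c(OCc3ccccc3)c1)C[CH+]2 | intermediate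
10 | octa-O-benzyl ether of the target, upper unit (2S,4R), lower unit (2R,3R) | c1ccccc1COc1ccc2c(c1)O[C@H](c1ccc(OCc3ccccc3)c(OCc3ccccc3)c1)C[C@H]2c1c(OCc3ccccc3)cc(OCc3ccccc3)c2c1O[C@H](c1cc(OCc3ccccc3)c(OCc3ccccc3)c(OCc3ccccc3)c1)[C@H](O)C2 | intermediate
11 | (2S,4R)-7,3',4'-trihydroxyflavan-(4β→8)-(−)-epigallocatechin | Oc1ccc2c(c1)O[C@H](c1ccc(O)c(O)c1)C[C@H]2c1c(O)cc(O)c2c1O[C@H](c1cc(O)c(O)c(O)c1)[C@H](O)C2 | target

Total step count: 6. Longest linear sequence: 5 steps (1 → 3 → 5 → 6 → 10 → 11).

**Steps most likely to fail**

Step 5. Four processes may intervene: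
- lasting loss of H-3 from the cation (elimination);
- attack of the cation on ring A of a second molecule of 6 (self-condensation);
- incomplete facial selectivity at C4;
- incomplete C8/C6 selectivity.

Fallback: the union is moved to the free-phenol level, where the electrophile is a neutral, less reactive and therefore more discriminating quinone methide and the phloroglucinol ring outruns the resorcinol ring by a wider margin. The fallback sets out from 5. Neutral hydrogenolysis (H2, Pd/C, EtOAc/EtOH) should give (2S)-7,3',4'-trihydroxyflavanone F1. A brief NaBH4 reduction (EtOH, 0 °C, N2) should then give the labile (2S,4S)-2-(3,4-dihydroxyphenyl)chromane-4,7-diol F2, which is used crude. The contact time is kept short because the phenoxide of the flavanone can open ring C. In 0.1 M aqueous HCl at room temperature under nitrogen, with 7 in several-fold excess, this alcohol loses water to the ring-A p-quinone methide F3. C8 of 7 captures it under the same pseudo-axial control. Chromatography on Sephadex LH-20 brings the fallback back to the route at 11, so that steps 4 and 6 fall away.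

Step 2. Insertion may be slow because the 7-alkoxychromone is a vinylogous ester. The electron-rich boronic acid may protodeboronate, and ring opening may erode the enantiomeric purity.

Fallback: C2 is set by resolution through the ketone instead of by C–C bond formation. The fallback sets out from 1.
- Claisen–Schmidt condensation with commercial 3,4-bis(benzyloxy)benzaldehyde (O=Cc1ccc(OCc2ccccc2)c(OCc2ccccc2)c1; KOH, EtOH) should give (E)-4'-benzyloxy-2'-hydroxy-3,4-bis(benzyloxy)chalcone F4.
- NaOAc in refluxing EtOH should close it (oxa-Michael addition) to the racemic tri-O-benzylflavanone F5.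
- Noyori-type asymmetric transfer hydrogenation is then run as a kinetic resolution (RuCl[(S,S)-TsDPEN](p-cymene), HCO2H/Et3N, EtOAc, rt, stopped near half conversion). The catalyst delivers hydride to give 4S alcohols, and only the 2S ketone can accept it on its favoured pseudo-axial face.
- The 2S ketone is thus reduced to 6, where the fallback comes back to the route. The unreacted (2R)-tri-O-benzylflavanone F6 is separated and returned to the racemate with base.

Step 4. The polyphenoxide may suffer air oxidation of the pyrogallol ring, C-benzylation of the phloroglucinol ring and base-induced epimerisation at C2.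

Fallback: the phenols are masked first and released one at a time. The fallback sets out from 7. Ac2O/pyridine should give the air-stable hexa-O-acetyl-(−)-epigallocatechin F7. With BnBr and K2CO3 in degassed DMF/MeOH the aryl acetates are methanolysed successively, and each phenoxide is benzylated as it appears, while the remaining acetates keep the rings electron-poor. The aliphatic 3-acetate is methanolysed last and cannot be benzylated by carbonate, so the fallback comes back to the route at 8.

**Further compounds**
F1 | step 5 | (2S)-7,3',4'-trihydroxyflavanone [(S)-butin] | Oc1ccc2c(c1)O[C@H](c1ccc(O)c(O)c1)CC2=O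
F2 | step 5 | (2S,4S)-2-(3,4-dihydroxyphenyl)chromane-4,7-diol | Oc1ccc2c(c1)O[C@H](c1ccc(O)c(O)c1)C[C@@H]2O
F3 | step 5 | (2S)-2-(3,4-dihydroxyphenyl)-2,3-dihydro-7H-chromen-7-one (ring-A p-quinone methide) | O=C1C=CC2=CC[C@@H](c3ccc(O)c(O)c3)OC2=C1
F4 | step 2 | (E)-1-[4-(benzyloxy)-2-hydroxyphenyl]-3-[3,4-bis(benzyloxy)phenyl]prop-2-en-1-one | O=C(/C=C/c1ccc(OCc2ccccc2)c(OCc2ccccc2)c1)c1ccc(OCc2ccccc2)cc1O
F5 | step 2 | rac-7-(benzyloxy)-2-[3,4-bis(benzyloxy)phenyl]chroman-4-one | c1ccccc1COc1ccc2c(c1)OC(c1ccc(OCc3ccccc3)c(OCc3ccccc3)c1)CC2=O
F6 | step 2 | (2R)-7-(benzyloxy)-2-[3,4-bis(benzyloxy)phenyl]chroman-4-one | c1ccccc1COc1ccc2c(c1)O[C@@H](c1ccc(OCc3ccccc3)c(OCc3ccccc3)c1)CC2=O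
F7 | step 4 | hexa-O-acetyl-(−)-epigallocatechin, (2R,3R) | CC(=O)Oc1cc(OC(C)=O)c2c(c1)O[C@H](c1cc(OC(C)=O)c(OC(C)=O)c(OC(C)=O)c1)[C@H](OC(C)=O)C2
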